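in all of them: starting material 0.092 M; protic impurity 0.0184 M

|  | reagent | second substrate | temperature | remark | time |
|---|---|---|---|---|---|
| elm | 0.092 M | 0.46 M | 70 °C | the very flask that is asked about, followed so far |  |
| maple | 0.092 M | 0.46 M | 55 °C | run made earlier |  |
| flask | 0.0920 M | 0.460 M | 70 °C |  | 6.0 h |

| run | time / min | target / % | starting material / % |
|---|---|---|---|
| elm | 25.0 | 36.3 | 51.6 |
| elm | 40.0 | 37.5 | 51.7 |
| elm | 80.0 | 37.0 | 51.1 |
| elm | 150 | 37.3 | 50.9 |
| elm | 300 | 37.5 | 51.5 |
| maple | 50.0 | 30.3 | 51.5 |
| maple | 80.0 | 29.6 | 50.8 |
| maple | 180 | 28.7 | 50.4 |
| maple | 300 | 29.1 | 50.1 |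
| maple | 600 | 28.9 | 49.7 |

(scatter of a reading: 0.3 percentage points)

- blue: change nothing and wait 2.0 h more
- grey: at 6.0 h add reagent, 100% of the amount charged, then wait 2.0 h
- violet: at 6.0 h raise the temperature by 15 K, then wait 2.0 h
- green: at 6.0 h take out 90% of the target then present, then wait 2.0 h

- target taken out counts as made
- additions bring no volume worth counting

- target, in percent of the starting material first charged, at 6.0 h
- the remedy with the largest gain of target, or "none" below 2 percentage points (blue / grey / violet / green / none)
- target present, with what was taken out counted in, in percent of the starting material first charged, after violet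
- target present, with what was taken out counted in, in percent of the starting material first charged, after green

How much starting material has the elm run used? Over its last 4 readings the mean left is 51.3%, so 48.7% is used, and the mean target is 37.3%.

Does that move? From 40.0 min to 300 min the target stays between 37.0% and 37.5%, so my answer for 6.0 h is 37.3%, and blue gains nothing.

Where is the rest? It is used but not target, and the maple run has more of it: 29.0% target from 50.1% used.

Couldn't a plain side reaction with a fixed share do that? Not in the maple run: there the starting material still creeps down while the target falls by 1.4 percentage points, against a scatter of 0.3 points. Target is turning into the missing part, and the fall stops with target still there, so I read a balance between the two, which is thermodynamic control.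

So what do you carry? The split r, the missing part over the target, c(missing)/c(target): 0.305 at 70 °C and 0.728 at 55 °C. Target is then the used amount divided by 1 + r.

Does the split have time to set again? The elm run reads flat from 40.0 min on, and that is less than the 2.0 h allowed.

Violet? The step from 55 °C to 70 °C divided r by 2.39. I take the same factor for the next 15 K, giving r = 0.128, and with the used amount unchanged, 43.2%.

Green? 33.6% comes out, the remainder splits again, and the total is 45.2%.

Grey? If fresh reagent uses the same fraction of the remaining starting material, a guess, the gain is 19 points, more than green's 7.9 points or violet's 5.9 points. I choose grey.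

The forecast gives 37.2%, grey, 37.2% after violet and 37.2% after green: “Heating and removing target also do nothing, because no reagent is left.” We part on violet and green.

The flask gives 37.3%, grey with a gain of 25 points, 42.7% after violet and 45.3% after green.

    reagent ⇌ dormant form (K = 0.390, k = 0.0340 min⁻¹, Ea = 95.0 kJ mol⁻¹, ΔH = −85.0 kJ mol⁻¹)
    second substrate + reagent → second product (k = 0.450 M⁻¹ min⁻¹, Ea = 71.0 kJ mol⁻¹)
    second substrate + protic impurity → quenched substrate (k = 3.80 M⁻¹ min⁻¹, Ea = 55.0 kJ mol⁻¹)
    target ⇌ isomer of the product (K = 0.310, k = 0.120 min⁻¹, Ea = 103 kJ mol⁻¹, ΔH = −52.0 kJ mol⁻¹)
    starting material + reagent → target (k = 2.70 M⁻¹ min⁻¹, Ea = 65.0 kJ mol⁻¹)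
    (constants at 70 °C)

Target and isomer of the product relax towards each other with a half-life of 1.37 min, short against 6.0 h. The split gave 45.2% for green. One more flask, charged with 0.037 M of starting material, keeps 36.6% at 6.0 h, so its used part divided by 1 + r gives 48.6%, and that flask holds 48.4% target.

The runs stem from a simulated flask on assumed constants, noise included.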